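**Retrosynthetic overview**
- The angelate is cut back to the (S)-carbinol, and that to the 5-acetyl ketone by reagent-controlled reduction, so the side-chain stereocentre is set last.
- Only one ring is formed, the dihydrofuran. As in the presumed biosynthesis from a C5-substituted 4-hydroxyacetophenone, the phenolic oxygen closes onto C-2' of an epoxidised side chain. Here the epoxide sits at C-1'/C-2' and is opened with net retention through a palladium allyl while the phenol's acetyl is relayed to O-3, which gives the cis-2,3 pair and the 3-acetate in one step.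
- The trans-vinyl epoxide comes from asymmetric sulfur-ylide epoxidation of 2-acetoxy-5-acetylbenzaldehyde with the ylide of methyl 2-(bromomethyl)acrylate.
- The aldehyde comes from ortho-formylation and O-acetylation of 4'-hydroxyacetophenone.

Assumption: the (1S,4S,5S) antipode of isothiocineole is taken as the one that delivers the (2S,3S)-epoxide; if the sense is opposite, its mirror image (from the other limonene enantiomer) is used and nothing else changes.

**Step 1**
Reactants: 1 4'-hydroxyacetophenone
Product: 2 5-acetyl-2-hydroxybenzaldehyde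
Conditions: MgCl2, Et3N, (CH2O)n, MeCN, reflux; then 1 M HCl
Reagents that add atoms: formaldehyde (as paraformaldehyde), C=O
Why: Magnesium-phenoxide-directed ortho-hydroxymethylation followed by Oppenauer-type hydride transfer to a second formaldehyde (Casnati–Skattebøl ortho-formylation) reacts only at the two equivalent positions ortho to OH.

**Step 2**
Reactants: 2 5-acetyl-2-hydroxybenzaldehyde
Product: 3 4-acetyl-2-formylphenyl acetate
Conditions: Ac2O, pyridine, CH2Cl2, 0 °C → rt
Reagents that add atoms: acetic anhydride, CC(=O)OC(C)=O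
Why: Simple O-acylation of the acidic phenol, which masks it and stores the acetyl group that later ends up on O-3.

**Step 3**
Reactants: 3 4-acetyl-2-formylphenyl acetate; 4 methyl 2-(bromomethyl)acrylate; 5 (1S,4S,5S)-isothiocineole
Product: 7 methyl 2-[(2S,3S)-3-(2-acetoxy-5-acetylphenyl)oxiran-2-yl]acrylate, via sulfonium bromide 6 (not isolated)
Conditions: 4 + 5, MeCN, rt (→ 6); then 3, Cs2CO3, MeCN, −20 → 0 °C
Reagents that add atoms: none
Why: Asymmetric Corey–Chaykovsky (Aggarwal-type) epoxidation, in which the semi-stabilised 2-substituted allyl ylide adds to the aldehyde much faster than to the aryl methyl ketone, the anti-betaine closes to the trans-epoxide, and the bicyclic sulfide sets both epoxide carbons by reagent control (any betaine that instead relays acetyl and closes through the phenoxide gives 8, the same stereoisomer the next step makes).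

**Step 4**
Reactants: 7 methyl 2-[(2S,3S)-3-(2-acetoxy-5-acetylphenyl)oxiran-2-yl]acrylate
Product: 8 methyl 2-[(2S,3S)-3-acetoxy-5-acetyl-2,3-dihydro-1-benzofuran-2-yl]acrylate
Conditions: Pd2(dba)3·CHCl3 (2.5 mol %), dppe (5 mol %), THF, 0 °C → rt
Reagents that add atoms: none
Why: Proposed new method: zerovalent palladium ionises the vinyl epoxide with inversion at C-2 to a 2-(methoxycarbonyl)allyl palladium alkoxide, the C-3 alkoxide takes the acetyl from the neighbouring aryl acetate through a six-membered transition state, and the released phenoxide attacks C-2 anti to palladium in a 5-exo closure (double inversion, hence retention, so the trans-epoxide maps onto the cis-2,3 product with C-3 untouched); the closest known reactions are Tsuji–Trost opening of vinyl epoxides with net retention and the branched-selective O-arylation of Morita–Baylis–Hillman-type π-allyls by phenols.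

**Step 5**
Reactants: 8 methyl 2-[(2S,3S)-3-acetoxy-5-acetyl-2,3-dihydro-1-benzofuran-2-yl]acrylate
Product: 9 methyl 2-[(2S,3S)-3-acetoxy-5-[(1S)-1-hydroxyethyl]-2,3-dihydro-1-benzofuran-2-yl]acrylate
Conditions: (R)-2-methyl-CBS-oxazaborolidine (20 mol %), catecholborane (1.6 equiv), toluene, −78 → −40 °C; then MeOH, aq. NH4Cl
Reagents that add atoms: none
Why: Corey–Bakshi–Shibata reduction with aryl as the large group, where the (R)-catalyst gives the (S)-carbinol under reagent control and catecholborane at low temperature leaves the acrylate, methyl ester and acetate untouched.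

**Step 6**
Reactants: 9 methyl 2-[(2S,3S)-3-acetoxy-5-[(1S)-1-hydroxyethyl]-2,3-dihydro-1-benzofuran-2-yl]acrylate; 10 angelic acid
Product: 12 methyl 2-[(2S,3S)-3-acetoxy-5-{(1S)-1-[(2Z)-2-methylbut-2-enoyloxy]ethyl}-2,3-dihydro-1-benzofuran-2-yl]acrylate, via mixed anhydride 11 (not isolated)
Conditions: 10, 2,4,6-trichlorobenzoyl chloride, Et3N, toluene, rt (→ 11); then 9, toluene, 60 °C, no DMAP
Reagents that add atoms: none
Why: Yamaguchi-type acylation through the hindered mixed anhydride without a nucleophilic catalyst transfers the angeloyl group with retention at the carbinol carbon and without Z-to-E isomerisation.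

**Compound list**
1 | 4'-hydroxyacetophenone | CC(=O)c1ccc(O)cc1 | starting material
2 | 5-acetyl-2-hydroxybenzaldehyde | CC(=O)c1ccc(O)c(C=O)c1 | intermediate
3 | 4-acetyl-2-formylphenyl acetate | CC(=O)Oc1ccc(C(C)=O)cc1C=O | intermediate
4 | methyl 2-(bromomethyl)acrylate | C=C(CBr)C(=O)OC | starting material
5 | (1S,4S,5S)-isothiocineole, (1S,4S,5S)-4,7,7-trimethyl-6-thiabicyclo[3.2.1]octane | C[C@H]1CC[C@H]2C[C@@H]1SC2(C)C | starting material
6 | S-[2-(methoxycarbonyl)allyl]sulfonium bromide of 5 (alkyl group exo on sulfur) | C[C@H]1CC[C@H]2C[C@@H]1[S@+](CC(=C)C(=O)OC)C2(C)C.[Br-] | intermediate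
7 | methyl 2-[(2S,3S)-3-(2-acetoxy-5-acetylphenyl)oxiran-2-yl]acrylate (trans-epoxide) | C=C(C(=O)OC)[C@@H]1O[C@H]1c1cc(C(C)=O)ccc1OC(C)=O | intermediate
8 | methyl 2-[(2S,3S)-3-acetoxy-5-acetyl-2,3-dihydro-1-benzofuran-2-yl]acrylate (2,3-cis) | C=C(C(=O)OC)[C@@H]1Oc2ccc(C(C)=O)cc2[C@@H]1OC(C)=O | intermediate
9 | methyl 2-[(2S,3S)-3-acetoxy-5-[(1S)-1-hydroxyethyl]-2,3-dihydro-1-benzofuran-2-yl]acrylate | C=C(C(=O)OC)[C@@H]1Oc2ccc([C@H](C)O)cc2[C@@H]1OC(C)=O | intermediate
10 | angelic acid, (2Z)-2-methylbut-2-enoic acid | C/C=C(/C)C(=O)O | starting material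
11 | angelic 2,4,6-trichlorobenzoic anhydride | C/C=C(/C)C(=O)OC(=O)c1c(Cl)cc(Cl)cc1Cl | intermediate
12 | methyl 2-[(2S,3S)-3-acetoxy-5-{(1S)-1-[(2Z)-2-methylbut-2-enoyloxy]ethyl}-2,3-dihydro-1-benzofuran-2-yl]acrylate | C=C(C(=O)OC)[C@@H]1Oc2ccc([C@H](C)OC(=O)/C(C)=C\C)cc2[C@@H]1OC(C)=O | target

**Total step count:** 6. **Longest linear sequence:** 6 steps (1 → 2 → 3 → 7 → 8 → 9 → 12).

**Steps most likely to fail**

Step 4. The π-allyl may lose its configurational memory by η3–η1–η3 exchange through the CH2 terminus (giving the C-2 epimer), the alkoxide may close to a 2,5-dihydrofuran before the acetyl shift, or 8 may re-ionise. The fallback replaces the palladium allyl by two separate SN2 inversions on the mirror-image epoxide. It sets out from aldehyde 3, which is epoxidised as in step 3 but with (1R,4R,5R)-isothiocineole, through the antipodal sulfonium bromide F3 to methyl 2-[(2R,3R)-3-(2-acetoxy-5-acetylphenyl)oxiran-2-yl]acrylate F4. BF3·OEt2 in CH2Cl2 at −78 °C, followed by aqueous NaHCO3, lets the neighbouring aryl acetate open the epoxide at the benzylic carbon with inversion, giving methyl (3R,4S)-4-acetoxy-4-(5-acetyl-2-hydroxyphenyl)-3-hydroxy-2-methylidenebutanoate F5. Mitsunobu etherification (PPh3, DIAD, THF, 0 °C) then closes O–C-2 by 5-exo-tet displacement with inversion and comes back to the route at 8.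

Step 3. The ester-bearing allyl ylide is untested with this sulfide, so ee and trans/cis ratio may be poor, and the ylide may add to its own acrylate. The fallback sets out from aldehyde 3 and separates olefination from oxidation. Wittig reaction with the ylide from [2-(methoxycarbonyl)prop-2-en-1-yl]triphenylphosphonium bromide F1 (from 4 and PPh3; NaN(SiMe3)2, THF, −78 °C) gives methyl (3E)-4-(2-acetoxy-5-acetylphenyl)-2-methylidenebut-3-enoate F2. Shi epoxidation of its styrenyl double bond with the L-fructose-derived Shi ketone and Oxone (2KHSO5·KHSO4·K2SO4) at pH 8 (NaHCO3), used promptly because such dienes dimerise, then comes back to the route at 7.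

Step 6. The angelate may isomerise to the tiglate, and heating with amine may eliminate the cis-3-acetate to the benzofuran. The fallback sets out from ketone 8 and makes the ester bond with inversion under neutral conditions. Reduction with (S)-2-methyl-CBS-oxazaborolidine and catecholborane gives methyl 2-[(2S,3S)-3-acetoxy-5-[(1R)-1-hydroxyethyl]-2,3-dihydro-1-benzofuran-2-yl]acrylate F6. Mitsunobu esterification with angelic acid 10 (PPh3, DIAD, toluene, −20 °C) inverts the carbinol and comes back to the route at 12.

**Further compounds**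
F1 | step 3 | [2-(methoxycarbonyl)prop-2-en-1-yl]triphenylphosphonium bromide | C=C(C[P+](c1ccccc1)(c1ccccc1)c1ccccc1)C(=O)OC.[Br-]
F2 | step 3 | methyl (3E)-4-(2-acetoxy-5-acetylphenyl)-2-methylidenebut-3-enoate | C=C(C(=O)OC)/C=C/c1cc(C(C)=O)ccc1OC(C)=O
F3 | step 4 | S-[2-(methoxycarbonyl)allyl]sulfonium bromide of (1R,4R,5R)-isothiocineole | C[C@@H]1CC[C@@H]2C[C@H]1[S@@+](CC(=C)C(=O)OC)C2(C)C.[Br-]
F4 | step 4 | methyl 2-[(2R,3R)-3-(2-acetoxy-5-acetylphenyl)oxiran-2-yl]acrylate | C=C(C(=O)OC)[C@H]1O[C@@H]1c1cc(C(C)=O)ccc1OC(C)=O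
F5 | step 4 | methyl (3R,4S)-4-acetoxy-4-(5-acetyl-2-hydroxyphenyl)-3-hydroxy-2-methylidenebutanoate | C=C(C(=O)OC)[C@@H](O)[C@@H](OC(C)=O)c1cc(C(C)=O)ccc1O
F6 | step 6 | methyl 2-[(2S,3S)-3-acetoxy-5-[(1R)-1-hydroxyethyl]-2,3-dihydro-1-benzofuran-2-yl]acrylate | C=C(C(=O)OC)[C@@H]1Oc2ccc([C@@H](C)O)cc2[C@@H]1OC(C)=O
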